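5 questions stand open: one share for each of the 4 new flasks, plus the choice of the best.

| flask | substrate | coupling partner | temperature | remark | time |
|---|---|---|---|---|---|
| winter | 0.10 M | 0.70 equiv | 35 °C | run made earlier |  |
| spring | 0.14 M | 0.70 equiv | 50 °C | run made earlier |  |
| dawn | 0.22 M | 0.70 equiv | 35 °C | run made earlier |  |
| Tuesday's | 0.10 M | 0.700 equiv (fed, over 12 min) |  | the addition at 10 °C, then warmed to 50 °C; the feed brings no volume worth counting | 20 min |
| Thursday's | 0.10 M | 0.700 equiv |  | everything together at the start at 10 °C, warmed to 50 °C at 12 min | 20 min |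
| Wednesday's | 0.10 M | 0.700 equiv (fed, over 12 min) | 50 °C | all else is in the flask from the start; the feed brings no volume worth counting | 20 min |
| Monday's | 0.10 M | 0.700 equiv | 50 °C | everything together at the start | 20 min |

- winter (time / min: target / %, isomer of the product / %, substrate / %): 4.00: 0, 8.3, 86.9; 10.0: 0, 13.9, 72.9; 20.0: 1.7, 22.1, 59.0; 30.0: 5.4, 26.8, 50.3; 40.0: 5.0, 25.8, 43.6
- spring (time / min: target / %, isomer of the product / %, substrate / %): 5.00: 4.2, 21.0, 57.1; 10.0: 7.8, 22.2, 42.1; 15.0: 11.8, 21.6, 35.9; 20.0: 13.9, 19.0, 30.7; 25.0: 16.0, 17.0, 29.5
- dawn (time / min: target / %, isomer of the product / %, substrate / %): 4.00: 1.9, 17.2, 76.4; 8.00: 0.9, 23.3, 61.5; 12.0: 2.4, 27.6, 51.1; 25.0: 4.0, 34.5, 35.4; 50.0: 2.1, 36.7, 25.4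

(scatter of a reading: 1 percentage point)

- the analysis behind the earlier runs scatters by 1 percentage point, standard deviation

1. the best flask by share of target in target plus isomer of the product; "all alike" if 1.5 percentage points covers them all (Tuesday's / Thursday's / Wednesday's / Monday's / all alike)
2. share of target in target plus isomer of the product at the end, Tuesday's
3. share of target in target plus isomer of the product at the end, Thursday's
4. share of target in target plus isomer of the product at the end, Wednesday's
5. share of target in target plus isomer of the product at the end, Monday's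

The spring run is the one earlier run at 50 °C, and its share of target in the pair of target plus isomer climbs at each reading, from 16.7% at 5.00 min to 48.5% at 25.0 min. Let u be the isomer's part of that pair. If du/dt = −a·u, u decays exponentially, and these two readings give 0.0240 min⁻¹ for a, the ageing constant, the first-order rate of loss of the isomer's part of the pair. The curve drawn from it has no knee. It is steepest at the start, crosses the point where target equals isomer near 26.2 min, and bends toward a pair made wholly of target.

The reckoning here carries this curve from 0.14 M to 0.10 M, which is an assumption. Read at 20 min, it puts Monday's at 41.9%. Taken as younger by half the feed, which is a second assumption, Wednesday's pair gets 32.9%. Tuesday's and Thursday's have 8.00 min hot, which gives 22.5%.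

The forecast, a separate reckoning, names Monday's as best, at 39%. It gives Wednesday's 29% (22% to 36%), in its words “Wednesday's feed delays it”, Tuesday's 16.5% and Thursday's 17%.

The flasks give Wednesday's as best: Wednesday's 51.2%, Monday's 45.2%, Tuesday's 25.7%, Thursday's 25.3%.

    substrate ⇌ tautomer (K = 1.20, k = 2.30 × 10⁻⁴ s⁻¹, Ea = 101 kJ mol⁻¹, ΔH = −68.0 kJ mol⁻¹)
    substrate + coupling partner ⇌ isomer of the product (K = 9.60 L mol⁻¹, k = 0.0170 L mol⁻¹ s⁻¹, Ea = 64.0 kJ mol⁻¹, ΔH = −45.0 kJ mol⁻¹)
    coupling partner + tautomer → target (k = 0.320 L mol⁻¹ s⁻¹, Ea = 45.0 kJ mol⁻¹)
    2 substrate → self-condensation product (k = 0.00390 L mol⁻¹ s⁻¹, Ea = 68.0 kJ mol⁻¹)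
    (constants at 50 °C)

On the curve drawn from the spring run, Wednesday's share stands at 27.3 min, later than the 20 min on its clock. In Monday's flask, as charged, tautomer has a half-life of 0.52 min by capture with coupling partner, far shorter than the 50 min of substrate's forward passing into tautomer. In Wednesday's flask at 5.07 min, tautomer falls back at 0.027 of the rate at which it goes on. Carried to 50 min with the ageing constant, Wednesday's share becomes 76.2%, and the same flask read then stands at 75.5%.

The runs stem from a simulated flask with constants of no real substance, and the scatter is random.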